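**Assumption:** the target is the (2S,3S,3aS) isomer defined by the given SMILES (aryl/methyl trans, methyl/allyl trans). "Ring A" is the ring that ends as the dienone; atom labels C2, C3, C3a, C7a follow the benzofuran numbering of the target.

## Retrosynthetic overview

1. The dihydrofuran ring and the C3a quaternary centre are made last in one operation: oxidative ipso-etherification of a (1S,2S)-1,2-diarylpropan-1-ol at the allyl-bearing carbon of ring A, a 1,2-allyl shift (C7a → C3a), and loss of one O-methyl group.
2. The allyl group is put on ring A by Suzuki–Miyaura coupling of the ortho-bromo alcohol.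
3. The C2 and C3 stereocentres come from an asymmetric hydrogenation of the racemic α-aryl ketone under dynamic kinetic resolution.
4. The ketone is assembled by Pd-catalysed α-arylation of 3,4,5-trimethoxypropiophenone with 4,5-dibromoveratrole.
5. The two arenes come from phenol + propanoyl chloride and from catechol; both benzene rings are bought, and the furan ring is the only ring formed.

## Route

Step 1
Reactants: 1 catechol (benzene-1,2-diol)
Product: 2 1,2-dimethoxybenzene
Conditions: MeI (2.4 equiv), K2CO3, acetone, reflux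
Reagents that add atoms: iodomethane CI
Why: Williamson ether synthesis on both phenols; no stereocentre is involved.

Step 2
Reactants: 2 1,2-dimethoxybenzene
Product: 3 1,2-dibromo-4,5-dimethoxybenzene
Conditions: Br2 (2.05 equiv), AcOH, 10 → 25 °C
Reagents that add atoms: bromine BrBr
Why: Electrophilic aromatic bromination; each methoxy group directs para, so substitution stops at the 4,5-dibromide.

Step 3
Reactants: 4 phenol; 5 propanoyl chloride
Product: 7 1-(4-hydroxyphenyl)propan-1-one, via phenyl propanoate 6 (not isolated)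
Conditions: CF3SO3H (solvent), 0 → 25 °C
Reagents that add atoms: none
Why: O-acylation followed by acid-promoted Fries rearrangement (Friedel–Crafts acylation), which is para-selective in CF3SO3H.

Step 4
Reactants: 7 1-(4-hydroxyphenyl)propan-1-one
Product: 8 1-(3,5-dibromo-4-hydroxyphenyl)propan-1-one
Conditions: Br2 (2.05 equiv), AcOH/H2O, 15 °C
Reagents that add atoms: bromine BrBr
Why: Electrophilic aromatic bromination at both positions ortho to the phenol, which is much faster than α-bromination of the ketone.

Step 5
Reactants: 8 1-(3,5-dibromo-4-hydroxyphenyl)propan-1-one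
Product: 10 1-(3,4,5-trimethoxyphenyl)propan-1-one, via sodium 2,6-dimethoxy-4-propanoylphenolate 9 (not isolated)
Conditions: NaOMe (4 equiv), CuBr (10 mol%), MeOH/DMF, 110 °C; then Me2SO4, 30 °C
Reagents that add atoms: sodium methoxide [Na+].[O-]C; dimethyl sulfate COS(=O)(=O)OC
Why: Copper-catalysed Ullmann-type methoxylation of both aryl bromides, then O-methylation of the phenolate in the same flask; the methanol co-solvent keeps the ketone enolate concentration negligible.

Step 6
Reactants: 10 1-(3,4,5-trimethoxyphenyl)propan-1-one; 3 1,2-dibromo-4,5-dimethoxybenzene (3 equiv)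
Product: 11 rac-2-(2-bromo-4,5-dimethoxyphenyl)-1-(3,4,5-trimethoxyphenyl)propan-1-one
Conditions: Pd2(dba)3 (1 mol%), [HP(t-Bu)3]BF4 (2.4 mol%), NaOt-Bu (1.3 equiv), THF, 50 °C
Reagents that add atoms: none
Why: Palladium-catalysed ketone α-arylation (Buchwald–Hartwig type) of the propiophenone enolate; excess dibromide and low temperature enforce mono-coupling, and the new stereocentre is formed racemic and configurationally labile.

Step 7
Reactants: 11 rac-2-(2-bromo-4,5-dimethoxyphenyl)-1-(3,4,5-trimethoxyphenyl)propan-1-one
Product: 12 (1S,2S)-2-(2-bromo-4,5-dimethoxyphenyl)-1-(3,4,5-trimethoxyphenyl)propan-1-ol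
Conditions: RuCl2[(R)-xylbinap][(R)-daipen] (0.5 mol%), KOt-Bu (5 mol%), H2 (10 atm), i-PrOH, 25 °C
Reagents that add atoms: none
Why: Noyori asymmetric hydrogenation under dynamic kinetic resolution; the α-aryl ketone racemises through its enolate, the catalyst delivers hydride to the Re face of the carbonyl (1S), and the Felkin–Anh-matched ketone enantiomer reacts faster (2S), giving the like diastereomer that becomes trans-C2/C3 of the target.

Step 8
Reactants: 12 (1S,2S)-2-(2-bromo-4,5-dimethoxyphenyl)-1-(3,4,5-trimethoxyphenyl)propan-1-ol; 13 potassium allyltrifluoroborate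
Product: 14 (1S,2S)-2-(2-allyl-4,5-dimethoxyphenyl)-1-(3,4,5-trimethoxyphenyl)propan-1-ol
Conditions: Pd(OAc)2 (3 mol%), RuPhos (2-dicyclohexylphosphino-2',6'-diisopropoxybiphenyl, 6 mol%), K2CO3 (3 equiv), toluene/H2O (10:1), 80 °C
Reagents that add atoms: none
Why: Suzuki–Miyaura cross-coupling of the aryl bromide with the allyl trifluoroborate; the weak carbonate base leaves the secondary alcohol and both stereocentres untouched.

Step 9
Reactants: 14 (1S,2S)-2-(2-allyl-4,5-dimethoxyphenyl)-1-(3,4,5-trimethoxyphenyl)propan-1-ol
Product: 17 (2S,3S,3aS)-3a-allyl-5-methoxy-3-methyl-2-(3,4,5-trimethoxyphenyl)-3,3a-dihydro-1-benzofuran-6(2H)-one, via 7a-allyl arenium ion 15 (not isolated), via O-methyloxocarbenium ion 16 (not isolated)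
Conditions: PhI(OCOCF3)2 (1.1 equiv), (CF3)2CHOH/CH2Cl2 (4:1), −30 → 20 °C; then aq NaHCO3
Reagents that add atoms: none
Why: Proposed new method: the trivalent iodine reagent oxidises the more electron-rich ring A (a 4,5-dialkyl-1,2-dimethoxybenzene) by two electrons, and the tethered hydroxyl attacks the radical cation at the allyl-bearing carbon para to a methoxy group (C7a) to give arenium ion 15; a suprafacial 1,2-allyl shift (Wagner–Meerwein, dienone–phenol type) to the neighbouring cationic carbon C3a then builds the quaternary centre and the much more stable 1,3-dialkoxyallyl cation 16, which loses its O-methyl group to trifluoroacetate; C2 and C3 are carried through unchanged, and C3a is set because ring closure goes through the twist in which the C2 aryl and C3 methyl groups are both pseudo-equatorial, which places the allyl group on the face anti to the C3 methyl before it migrates on that same face; the closest known reactions are the hypervalent-iodine ipso-cyclisation of para-substituted anisoles to dienones with loss of the O-methyl group and the acid-induced 1,2-shift of 4-allylcyclohexadienones and quinol ethers.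

## Compound list

1 | catechol (benzene-1,2-diol) | Oc1ccccc1O | starting material
2 | 1,2-dimethoxybenzene | COc1ccccc1OC | intermediate
3 | 1,2-dibromo-4,5-dimethoxybenzene | COc1cc(Br)c(Br)cc1OC | intermediate
4 | phenol | Oc1ccccc1 | starting material
5 | propanoyl chloride | CCC(Cl)=O | starting material
6 | phenyl propanoate | CCC(=O)Oc1ccccc1 | intermediate
7 | 1-(4-hydroxyphenyl)propan-1-one | CCC(=O)c1ccc(O)cc1 | intermediate
8 | 1-(3,5-dibromo-4-hydroxyphenyl)propan-1-one | CCC(=O)c1cc(Br)c(O)c(Br)c1 | intermediate
9 | sodium 2,6-dimethoxy-4-propanoylphenolate | CCC(=O)c1cc(OC)c([O-])c(OC)c1.[Na+] | intermediate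
10 | 1-(3,4,5-trimethoxyphenyl)propan-1-one | CCC(=O)c1cc(OC)c(OC)c(OC)c1 | intermediate
11 | rac-2-(2-bromo-4,5-dimethoxyphenyl)-1-(3,4,5-trimethoxyphenyl)propan-1-one | CC(C(=O)c1cc(OC)c(OC)c(OC)c1)c1cc(OC)c(OC)cc1Br | intermediate
12 | (1S,2S)-2-(2-bromo-4,5-dimethoxyphenyl)-1-(3,4,5-trimethoxyphenyl)propan-1-ol | O[C@H](c1cc(OC)c(OC)c(OC)c1)[C@H](c1cc(OC)c(OC)cc1Br)C | intermediate
13 | potassium allyltrifluoroborate | C=CC[B-](F)(F)F.[K+] | starting material
14 | (1S,2S)-2-(2-allyl-4,5-dimethoxyphenyl)-1-(3,4,5-trimethoxyphenyl)propan-1-ol | O[C@H](c1cc(OC)c(OC)c(OC)c1)[C@H](c1cc(OC)c(OC)cc1CC=C)C | intermediate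
15 | 7a-allyl arenium ion: O5-methyl oxocarbenium of (2S,3S,7aR)-7a-allyl-6-methoxy-3-methyl-2-(3,4,5-trimethoxyphenyl)-2,3-dihydro-1-benzofuran-5(7aH)-one, as trifluoroacetate (allyl on C7a anti to the C3 methyl) | C=CC[C@@]12C=C(OC)C(=[O+]C)C=C1[C@H](C)[C@@H](c1cc(OC)c(OC)c(OC)c1)O2.[O-]C(=O)C(F)(F)F | intermediate
16 | O-methyloxocarbenium ion: O6-methyl oxocarbenium of the (2S,3S,3aS) target, as trifluoroacetate | C=CC[C@]12C=C(OC)C(=[O+]C)C=C1O[C@H](c1cc(OC)c(OC)c(OC)c1)[C@H]2C.[O-]C(=O)C(F)(F)F | intermediate
17 | (2S,3S,3aS)-3a-allyl-5-methoxy-3-methyl-2-(3,4,5-trimethoxyphenyl)-3,3a-dihydro-1-benzofuran-6(2H)-one | C=CC[C@]12C=C(OC)C(=O)C=C1O[C@H](c1cc(OC)c(OC)c(OC)c1)[C@H]2C | target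

## Step count and risks

Total steps: 9. Longest linear sequence: 7 steps (4 → 7 → 8 → 10 → 11 → 12 → 14 → 17).

Three steps most likely to fail:

**Step 9 (the new cascade).** The ring-A radical cation of a 1,2-diarylpropan-1-ol can fragment at the C2–C3 bond to give 3,4,5-trimethoxybenzaldehyde. The trimethoxyphenyl ring can attack ring A in place of the hydroxyl. The allyl group can move to C7 and the ring then re-aromatise. The acid released can ionise the benzylic C2–O bond of 17.

The fallback uses known reactions and brings the allyl group in as a nucleophile onto a phenol-derived quinone monoketal. It sets out from 12 and comes back at 17. Compound 12 is borylated (B2pin2, PdCl2(dppf), KOAc, dioxane, 90 °C) to the aryl pinacol boronate (1S,2S)-2-[4,5-dimethoxy-2-(4,4,5,5-tetramethyl-1,3,2-dioxaborolan-2-yl)phenyl]-1-(3,4,5-trimethoxyphenyl)propan-1-ol F1. This is oxidised in the same flask (H2O2, NaOH) to the phenol (1S,2S)-2-(2-hydroxy-4,5-dimethoxyphenyl)-1-(3,4,5-trimethoxyphenyl)propan-1-ol F2. PhI(OAc)2 in MeOH converts this para-methoxyphenol into the quinone monoketal 2-[(1S,2S)-1-hydroxy-1-(3,4,5-trimethoxyphenyl)propan-2-yl]-4,4,5-trimethoxycyclohexa-2,5-dien-1-one F3; the trimethoxyphenyl ring is not a phenol and stays untouched. Allyltrimethylsilane and BF3·OEt2 (CH2Cl2, −78 → 0 °C) ionise the ketal, and Sakurai allylation takes place at the alkyl-bearing carbon next to the carbonyl. That is the position at which propenylbenzenes add to 2-alkyl-4,4,5-trimethoxycyclohexadienone cations in the biomimetic syntheses of this neolignan class. The side-chain hydroxyl then closes onto the vinylogous ester with loss of methanol to give 17. Allylic 1,3-strain should direct the silane anti to the C3 methyl; this selectivity is less certain than in the main route, and any C3a epimer is removed by chromatography.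

**Step 6 (α-arylation with the dibromide).** The product enolate can cyclise onto the second C–Br bond to give a 2-aryl-3-methylbenzofuran, and double coupling is possible.

The fallback sets out from 2 and 10 and comes back at 11. Compound 2 is monobrominated (N-bromosuccinimide, MeCN, 0 °C) to 4-bromo-1,2-dimethoxybenzene F4. This is used in the same α-arylation with 10 to give rac-2-(3,4-dimethoxyphenyl)-1-(3,4,5-trimethoxyphenyl)propan-1-one F5, which has no second halide. Electrophilic bromination of F5 (N-bromosuccinimide, MeCN, 0 °C, dark) goes para to a methoxy group and ortho to the side chain on the electron-rich ring; the benzoyl ring is deactivated. This gives 11.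

**Step 7 (dynamic kinetic hydrogenation).** Racemisation may be too slow, or the catalyst and Felkin–Anh preferences may not reinforce each other, lowering dr and ee.

The fallback sets out from 11 and comes back at 12. Catalyst-controlled reduction without dynamic resolution (Me-CBS oxazaborolidine, i.e. the B-methyl oxazaborolidine from diphenylprolinol, as the antipode that furnishes 12, with BH3·SMe2, THF, −20 °C) reduces both ketone enantiomers to the 1S alcohols. This gives 12 together with its diastereomer (1S,2R)-2-(2-bromo-4,5-dimethoxyphenyl)-1-(3,4,5-trimethoxyphenyl)propan-1-ol F6. The two are separated by chromatography; F6 is oxidised back to 11 with Dess–Martin periodinane and recycled.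

## Further compounds

F1 | step 9 | (1S,2S)-2-[4,5-dimethoxy-2-(4,4,5,5-tetramethyl-1,3,2-dioxaborolan-2-yl)phenyl]-1-(3,4,5-trimethoxyphenyl)propan-1-ol | O[C@H](c1cc(OC)c(OC)c(OC)c1)[C@H](c1cc(OC)c(OC)cc1B1OC(C)(C)C(C)(C)O1)C
F2 | step 9 | (1S,2S)-2-(2-hydroxy-4,5-dimethoxyphenyl)-1-(3,4,5-trimethoxyphenyl)propan-1-ol | O[C@H](c1cc(OC)c(OC)c(OC)c1)[C@H](c1cc(OC)c(OC)cc1O)C
F3 | step 9 | 2-[(1S,2S)-1-hydroxy-1-(3,4,5-trimethoxyphenyl)propan-2-yl]-4,4,5-trimethoxycyclohexa-2,5-dien-1-one | O[C@H](c1cc(OC)c(OC)c(OC)c1)[C@H](C1=CC(OC)(OC)C(OC)=CC1=O)C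
F4 | step 6 | 4-bromo-1,2-dimethoxybenzene | COc1ccc(Br)cc1OC
F5 | step 6 | rac-2-(3,4-dimethoxyphenyl)-1-(3,4,5-trimethoxyphenyl)propan-1-one | CC(C(=O)c1cc(OC)c(OC)c(OC)c1)c1ccc(OC)c(OC)c1
F6 | step 7 | (1S,2R)-2-(2-bromo-4,5-dimethoxyphenyl)-1-(3,4,5-trimethoxyphenyl)propan-1-ol | O[C@H](c1cc(OC)c(OC)c(OC)c1)[C@@H](c1cc(OC)c(OC)cc1Br)C
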